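**Plan**
1. Retrosynthesis: the four phenol protecting groups (MOM) and the 3‑OH go first; ring C is then cut at all three bonds of C2 (C2–C1′, C2–C3, O1–C2), so that C2 becomes carbon monoxide, the B ring an aryl bromide and the A ring an o‑hydroxyacetophenone.
2. Enabling feature: C2 of the 4‑pyranone ring is an acyl‑level carbon bonded only to O1, C3 and C1′. The only free phenol of the A‑ring ketone lies between the acetyl carbon and the quaternary substituent, which fixes O1 and so the 8‑ (not 6‑) position.
3. A ring: the 2‑methylbut‑3‑en‑2‑yl group comes from aromatic Claisen rearrangement of the 4‑O‑prenyl ether of symmetric 2,4,6‑trihydroxyacetophenone (one regioisomer by symmetry).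
4. B ring: 4‑bromophenol is ortho‑C‑prenylated, ortho‑formylated, converted to the catechol by Dakin oxidation and MOM‑protected.
5. Forward order: both benzene rings are bought; ring C closes in the three‑component carbonylative step; C3–H is then turned into C3–OH and the MOM groups are removed.
6. Stereochemistry: none to set.

Key step: step 8

Remark: the target has no stereocentre and no configured double bond, so the given structure is achiral and the route needs no stereocontrol.

**Step 1**
Reactants: 1 1-(2,4,6-trihydroxyphenyl)ethan-1-one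
Product: 2 1-[2,6-dihydroxy-4-(3-methylbut-2-en-1-yloxy)phenyl]ethan-1-one
Conditions: prenyl bromide (1.0 equiv), K2CO3 (1.0 equiv), acetone, reflux
Reagents that add atoms: prenyl bromide (1-bromo-3-methylbut-2-ene), CC(C)=CCBr
Why: Williamson O‑alkylation; the 4‑OH is the most acidic phenol (para to the acetyl group) and is not tied up in the hydrogen bond to C=O, so one equivalent of halide with a weak base should etherify it selectively.

**Step 2**
Reactants: 2 1-[2,6-dihydroxy-4-(3-methylbut-2-en-1-yloxy)phenyl]ethan-1-one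
Product: 3 1-[2,4,6-trihydroxy-3-(2-methylbut-3-en-2-yl)phenyl]ethan-1-one
Conditions: PhNEt2, 190 °C, sealed tube, Ar
Reagents that add atoms: none
Why: Aromatic Claisen ([3,3]‑sigmatropic) rearrangement; the two ortho positions are equivalent by symmetry and the para position carries the acetyl group, so only the ortho product with the inverted 1,1‑dimethylallyl chain can form and re‑aromatise.

**Step 3**
Reactants: 3 1-[2,4,6-trihydroxy-3-(2-methylbut-3-en-2-yl)phenyl]ethan-1-one
Product: 4 1-[2-hydroxy-4,6-bis(methoxymethoxy)-3-(2-methylbut-3-en-2-yl)phenyl]ethan-1-one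
Conditions: MOMCl (2.2 equiv), i-Pr2NEt, CH2Cl2, 0 °C → rt
Reagents that add atoms: chloromethyl methyl ether (MOMCl), COCCl
Why: Chemoselective MOM ether formation; the 2‑OH is wedged between the acetyl group and the quaternary carbon and is held in the hydrogen bond to C=O, so the 4‑ and 6‑OH should react first and leave exactly the phenol that is to become O1.

**Step 4**
Reactants: 5 4-bromophenol
Product: 6 4-bromo-2-(3-methylbut-2-en-1-yl)phenol
Conditions: NaH (1.0 equiv), toluene, 0 °C; prenyl bromide, rt
Reagents that add atoms: prenyl bromide (1-bromo-3-methylbut-2-ene), CC(C)=CCBr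
Why: ortho‑C‑alkylation of a sodium phenoxide in a non‑polar solvent (tight ion pair, attack at the carbon next to O–Na); the para position is blocked by bromine and the two ortho positions are equivalent.

**Step 5**
Reactants: 6 4-bromo-2-(3-methylbut-2-en-1-yl)phenol
Product: 7 5-bromo-2-hydroxy-3-(3-methylbut-2-en-1-yl)benzaldehyde
Conditions: MgCl2, Et3N, (CH2O)n, MeCN, reflux
Reagents that add atoms: paraformaldehyde (as formaldehyde), C=O
Why: Magnesium‑mediated ortho‑formylation of a phenol (Casnati–Skattebøl); the magnesium phenoxide directs the formyl group to the only free ortho position, and the alkene and the bromide are untouched.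

**Step 6**
Reactants: 7 5-bromo-2-hydroxy-3-(3-methylbut-2-en-1-yl)benzaldehyde
Product: 9 5-bromo-3-(3-methylbut-2-en-1-yl)benzene-1,2-diol, via aryl formate 8 (not isolated)
Conditions: 30% H2O2, NaOH, THF–H2O, 0 °C → rt, Ar; HCl work-up
Reagents that add atoms: hydrogen peroxide, OO
Why: Dakin oxidation; hydroperoxide adds to the ortho‑hydroxybenzaldehyde, the electron‑rich aryl group migrates to oxygen and formate 8 is saponified in situ, while alkaline H2O2 does not epoxidise the unactivated trisubstituted alkene.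

**Step 7**
Reactants: 9 5-bromo-3-(3-methylbut-2-en-1-yl)benzene-1,2-diol
Product: 10 5-bromo-1,2-bis(methoxymethoxy)-3-(3-methylbut-2-en-1-yl)benzene
Conditions: MOMCl (2.5 equiv), i-Pr2NEt, CH2Cl2, 0 °C → rt
Reagents that add atoms: chloromethyl methyl ether (MOMCl), COCCl
Why: Standard MOM protection of both catechol OH groups, giving the base‑stable masking needed in steps 8 and 9.

**Step 8**
Reactants: 4 1-[2-hydroxy-4,6-bis(methoxymethoxy)-3-(2-methylbut-3-en-2-yl)phenyl]ethan-1-one; 10 5-bromo-1,2-bis(methoxymethoxy)-3-(3-methylbut-2-en-1-yl)benzene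
Product: 13 2-[3,4-bis(methoxymethoxy)-5-(3-methylbut-2-en-1-yl)phenyl]-5,7-bis(methoxymethoxy)-8-(2-methylbut-3-en-2-yl)-4H-chromen-4-one, via aryl ester 11 (not isolated), via 1,3-diketone 12 (not isolated)
Conditions: Pd(OAc)2 (cat.), dppb (cat.), DBU (3 equiv), CO (10 bar), DMSO, 120 °C
Reagents that add atoms: carbon monoxide, [C-]#[O+]
Why: Pd(0) inserts into the C1′–Br bond of 10 and CO inserts into the aryl–Pd bond, which creates the C2–C1′ bond (C2 is the CO carbon); the aroyl–Pd is taken up by the phenoxide of 4 to give ester 11, and DBU drives a Baker–Venkataraman 1,5‑acyl shift to the enolate carbon (C2–C3 bond) to give 1,3‑diketone 12. The closest known reaction type is the palladium‑catalysed carbonylative coupling of 2‑hydroxyacetophenones with aryl bromides to flavones, a three‑component union of ketone, CO and aryl halide. Ring C closes by 6‑exo‑trig attack of the phenolic oxygen on the aroyl carbonyl of 12 and loss of water from the hemiketal (O1–C2 bond), which gives the aromatic 4‑pyranone. No stereocentre is formed. The step needs the correct sense of ring closure, secured because the only free phenol of 4 is the one between the acetyl group and the quaternary carbon, and it needs carbonylation to win over Heck or direct arylation, secured by CO pressure, the bidentate phosphine and the poor Heck reactivity of a trisubstituted and a neopentyl‑type alkene. The MOM ethers and both C‑prenyl groups are inert to DBU in DMSO.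

**Step 9**
Reactants: 13 2-[3,4-bis(methoxymethoxy)-5-(3-methylbut-2-en-1-yl)phenyl]-5,7-bis(methoxymethoxy)-8-(2-methylbut-3-en-2-yl)-4H-chromen-4-one
Product: 16 2-[3,4-bis(methoxymethoxy)-5-(3-methylbut-2-en-1-yl)phenyl]-3-hydroxy-5,7-bis(methoxymethoxy)-8-(2-methylbut-3-en-2-yl)-4H-chromen-4-one, via 3-lithioflavone 14 (not isolated), via lithium borate 15 (not isolated)
Conditions: LDA, THF, −78 °C; B(OMe)3, −78 → 0 °C; AcOH, 30% H2O2, 0 °C → rt
Reagents that add atoms: hydrogen peroxide, OO
Why: C3–H lithiation of the flavone (the only vinylic C–H of the pyranone, acidified and directed by the C4 carbonyl), borylation and oxidative C–B to C–O conversion; this known flavone‑to‑flavonol sequence avoids electrophilic oxidants, which would attack the two alkenes.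

**Step 10**
Reactants: 16 2-[3,4-bis(methoxymethoxy)-5-(3-methylbut-2-en-1-yl)phenyl]-3-hydroxy-5,7-bis(methoxymethoxy)-8-(2-methylbut-3-en-2-yl)-4H-chromen-4-one
Product: 17 2-[3,4-dihydroxy-5-(3-methylbut-2-en-1-yl)phenyl]-3,5,7-trihydroxy-8-(2-methylbut-3-en-2-yl)-4H-chromen-4-one
Conditions: 3 M HCl, MeOH, 40 °C, Ar
Reagents that add atoms: none
Why: Acid‑catalysed acetal methanolysis of the four MOM ethers, under conditions mild enough that the prenyl and 1,1‑dimethylallyl groups should not cyclise onto the neighbouring phenols.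

**Compound list**
1 | 1-(2,4,6-trihydroxyphenyl)ethan-1-one | CC(=O)c1c(O)cc(O)cc1O | starting material
2 | 1-[2,6-dihydroxy-4-(3-methylbut-2-en-1-yloxy)phenyl]ethan-1-one | CC(=O)c1c(O)cc(OCC=C(C)C)cc1O | intermediate
3 | 1-[2,4,6-trihydroxy-3-(2-methylbut-3-en-2-yl)phenyl]ethan-1-one | CC(=O)c1c(O)cc(O)c(C(C)(C)C=C)c1O | intermediate
4 | 1-[2-hydroxy-4,6-bis(methoxymethoxy)-3-(2-methylbut-3-en-2-yl)phenyl]ethan-1-one | CC(=O)c1c(O)c(C(C)(C)C=C)c(OCOC)cc1OCOC | intermediate
5 | 4-bromophenol | Oc1ccc(Br)cc1 | starting material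
6 | 4-bromo-2-(3-methylbut-2-en-1-yl)phenol | Oc1ccc(Br)cc1CC=C(C)C | intermediate
7 | 5-bromo-2-hydroxy-3-(3-methylbut-2-en-1-yl)benzaldehyde | O=Cc1cc(Br)cc(CC=C(C)C)c1O | intermediate
8 | 5-bromo-2-hydroxy-3-(3-methylbut-2-en-1-yl)phenyl formate (not isolated) | O=COc1cc(Br)cc(CC=C(C)C)c1O | intermediate
9 | 5-bromo-3-(3-methylbut-2-en-1-yl)benzene-1,2-diol | Oc1cc(Br)cc(CC=C(C)C)c1O | intermediate
10 | 5-bromo-1,2-bis(methoxymethoxy)-3-(3-methylbut-2-en-1-yl)benzene | COCOc1cc(Br)cc(CC=C(C)C)c1OCOC | intermediate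
11 | 2-acetyl-3,5-bis(methoxymethoxy)-6-(2-methylbut-3-en-2-yl)phenyl 3,4-bis(methoxymethoxy)-5-(3-methylbut-2-en-1-yl)benzoate (not isolated) | CC(=O)c1c(OC(=O)c2cc(OCOC)c(OCOC)c(CC=C(C)C)c2)c(C(C)(C)C=C)c(OCOC)cc1OCOC | intermediate
12 | 1-[3,4-bis(methoxymethoxy)-5-(3-methylbut-2-en-1-yl)phenyl]-3-[2-hydroxy-4,6-bis(methoxymethoxy)-3-(2-methylbut-3-en-2-yl)phenyl]propane-1,3-dione (not isolated) | C=CC(C)(C)c1c(O)c(C(=O)CC(=O)c2cc(OCOC)c(OCOC)c(CC=C(C)C)c2)c(OCOC)cc1OCOC | intermediate
13 | 2-[3,4-bis(methoxymethoxy)-5-(3-methylbut-2-en-1-yl)phenyl]-5,7-bis(methoxymethoxy)-8-(2-methylbut-3-en-2-yl)-4H-chromen-4-one | C=CC(C)(C)c1c(OCOC)cc(OCOC)c2c(=O)cc(-c3cc(OCOC)c(OCOC)c(CC=C(C)C)c3)oc12 | intermediate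
14 | 3-lithio derivative of 13 (not isolated) | [Li]c1c(-c2cc(OCOC)c(OCOC)c(CC=C(C)C)c2)oc2c(C(C)(C)C=C)c(OCOC)cc(OCOC)c2c1=O | intermediate
15 | lithium trimethoxy(flavon-3-yl)borate derived from 14 (not isolated) | [Li+].CO[B-](OC)(OC)c1c(-c2cc(OCOC)c(OCOC)c(CC=C(C)C)c2)oc2c(C(C)(C)C=C)c(OCOC)cc(OCOC)c2c1=O | intermediate
16 | 2-[3,4-bis(methoxymethoxy)-5-(3-methylbut-2-en-1-yl)phenyl]-3-hydroxy-5,7-bis(methoxymethoxy)-8-(2-methylbut-3-en-2-yl)-4H-chromen-4-one | C=CC(C)(C)c1c(OCOC)cc(OCOC)c2c(=O)c(O)c(-c3cc(OCOC)c(OCOC)c(CC=C(C)C)c3)oc12 | intermediate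
17 | 2-[3,4-dihydroxy-5-(3-methylbut-2-en-1-yl)phenyl]-3,5,7-trihydroxy-8-(2-methylbut-3-en-2-yl)-4H-chromen-4-one | C=CC(C)(C)c1c(O)cc(O)c2c(=O)c(O)c(-c3cc(O)c(O)c(CC=C(C)C)c3)oc12 | target

**Step count and risks**
Total steps: 10. Longest linear sequence: 7 (steps 4 to 10).

Step 8 is the most likely to fail. The phenoxide of 4 is flanked by an acetyl group and a quaternary carbon, so capture of the aroyl–palladium may be slow. The acyl–palladium could then be lost to hydrolysis or reduction, non‑carbonylative coupling could compete, and cyclodehydration could stall. The fallback avoids palladium and gas and forms the same diketone by direct C‑aroylation of the ketone dianion. It sets out from 10 and 4. Bromide 10 is lithiated (n‑BuLi, THF, −78 °C) and carboxylated with CO2 to give 3,4-bis(methoxymethoxy)-5-(3-methylbut-2-en-1-yl)benzoic acid F1. Carbonyldiimidazole converts it into the acyl imidazolide [3,4-bis(methoxymethoxy)-5-(3-methylbut-2-en-1-yl)phenyl](1H-imidazol-1-yl)methanone F2. The dianion of 4 (LiHMDS, 3 equiv, THF, −78 °C) should be acylated at carbon by F2 to give diketone 12, here isolated. Cyclodehydration with NaOAc in AcOH at 90 °C should then give 13, where the route is rejoined.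

Step 2 is the second risk. At the rearrangement temperature the newly formed o‑(1,1‑dimethylallyl)phenol may add one of its flanking OH groups across the vinyl group, or the free triphenol may degrade. The fallback runs the rearrangement with every phenol masked as it forms. It sets out from 2, which is acetylated (Ac2O, pyridine) to 2-acetyl-5-(3-methylbut-2-en-1-yloxy)-1,3-phenylene diacetate F3. Heating F3 in PhNEt2 with Ac2O and NaOAc should give the Claisen product trapped as 2-acetyl-4-(2-methylbut-3-en-2-yl)benzene-1,3,5-triyl triacetate F4. Methanolysis (K2CO3, MeOH, rt, Ar) returns 3, where the route is rejoined.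

Step 9 is the third risk. Deprotonation at the benzylic‑allylic CH2 of the prenyl group or addition of the base to the chromone may compete with C3 lithiation, giving incomplete or unselective hydroxylation. The fallback brings in the 3‑oxygen by the Algar–Flynn–Oyamada reaction instead. It sets out from 10 and 4. Bromide 10 is lithiated (n‑BuLi, THF, −78 °C) and formylated with DMF to give 3,4-bis(methoxymethoxy)-5-(3-methylbut-2-en-1-yl)benzaldehyde F5. Claisen–Schmidt condensation with 4 (KOH, EtOH, rt) should give (E)-3-[3,4-bis(methoxymethoxy)-5-(3-methylbut-2-en-1-yl)phenyl]-1-[2-hydroxy-4,6-bis(methoxymethoxy)-3-(2-methylbut-3-en-2-yl)phenyl]prop-2-en-1-one F6. Oxidative cyclisation with H2O2 and NaOH in MeOH at 0 °C should give 16, where the route is rejoined. Aurone formation is the known side path for chalcones with a 6′‑alkoxy group.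

**Further compounds**
F1 | step 8 | 3,4-bis(methoxymethoxy)-5-(3-methylbut-2-en-1-yl)benzoic acid | OC(=O)c1cc(OCOC)c(OCOC)c(CC=C(C)C)c1
F2 | step 8 | [3,4-bis(methoxymethoxy)-5-(3-methylbut-2-en-1-yl)phenyl](1H-imidazol-1-yl)methanone | O=C(c1cc(OCOC)c(OCOC)c(CC=C(C)C)c1)n1ccnc1
F3 | step 2 | 2-acetyl-5-(3-methylbut-2-en-1-yloxy)-1,3-phenylene diacetate | CC(=O)Oc1cc(OCC=C(C)C)cc(OC(C)=O)c1C(C)=O
F4 | step 2 | 2-acetyl-4-(2-methylbut-3-en-2-yl)benzene-1,3,5-triyl triacetate | CC(=O)Oc1cc(OC(C)=O)c(C(C)(C)C=C)c(OC(C)=O)c1C(C)=O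
F5 | step 9 | 3,4-bis(methoxymethoxy)-5-(3-methylbut-2-en-1-yl)benzaldehyde | O=Cc1cc(OCOC)c(OCOC)c(CC=C(C)C)c1
F6 | step 9 | (E)-3-[3,4-bis(methoxymethoxy)-5-(3-methylbut-2-en-1-yl)phenyl]-1-[2-hydroxy-4,6-bis(methoxymethoxy)-3-(2-methylbut-3-en-2-yl)phenyl]prop-2-en-1-one | C=CC(C)(C)c1c(O)c(C(=O)/C=C/c2cc(OCOC)c(OCOC)c(CC=C(C)C)c2)c(OCOC)cc1OCOC
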